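Ask how much Z.J stands after 2.0 h as the charge of L rises from 0.080 M through 0.25 M to 0.80 M.

- [Z.J] at the end for midnight, dusk, summer, in this order
- how the row runs (falls all the way / rises all the way / rises, then falls / falls, then rises / hardly changes)

in all of them: D 88 mM (held); time 2.0 h

| run | L |
|---|---|
| midnight | 0.080 M |
| dusk | 0.25 M |
| summer | 0.80 M |

    G → J (k1 = 0.161 min⁻¹)
    Z + J → Z.J (k2 = 0.140 M⁻¹ min⁻¹)
    L ⇌ G, rate k3*(cs3 - [G]) while solid is left; crystals form when [G] > cs3 (cs3 = 26 mM, k3 = 0.00613 min⁻¹)
    D ⇌ Z, rate k4*(csat - [Z]) (k4 = 0.0254 min⁻¹, csat = 88 mM)

- given per volume of solution although it is solid: L
- at the start none of Z is dissolved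
- at the start none of L is in solution
- "hardly changes" means that all values lie within two and a half points (for a concentration: within two and a half percent of the largest)
- run time (midnight): 2.0 h

Start with the dissolution law, for that is how L enters the solution: its rate holds the solubility and the level of G, but not the charge, as long as solid is left. So take its rate with no G present, coefficient times solubility, 0.159 mM min⁻¹, and call that the ceiling. But does G stay low? It passes on to J with a half-life of 4.31 min, shorter than the run, and its level should sit near the ceiling over its rate constant, 0.990 mM, far below the solubility of 26 mM. So dissolution runs close to the ceiling and is the rate-limiting step in the supply of J.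

Now ask how long that lasts. Divide the charge of L by the ceiling and call this the emptying time, 8.37 h for midnight, the smallest charge. The run covers about a quarter of it. Dusk gets 26.1 h and summer 83.7 h, so solid outlasts the run in each flask. Z comes from D by a law without L in it. Commit, then, to a row that hardly changes, below the ceiling times the run, 19.1 mM; this reckoning stops short of the height.

The forecast goes further and prints a height: 0.0072 M, 0.0072 M, 0.0072 M, so that the row hardly changes. Solid that stays, it says, “makes all three runs identical”.

The flasks give 0.00718 M, 0.00718 M, 0.00718 M, so the row hardly changes. Midnight still holds 76.9% of its L at 2.00 h. Take the emptying time further out, to 20.0 h: midnight's 8.37 h lies below that time, and its L stands at 0%, while dusk's 26.1 h lies above it, and dusk's L stands at 26.3%.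

(The constants are those of an exercise, and the outcome is calculated.)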